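- If a rate falls by a steady fraction each minute, the target still to come is the present rate divided by that fraction, the closed integral of a decaying exponential, so I set out to bracket the dusk flask with that one division.

| setting | summer | midnight | noon | autumn | dusk |
|---|---|---|---|---|---|
| starting material | 50.0 mM | 30.0 mM | 50.0 mM | 100 mM | 50.0 mM |
| free catalyst | 0.250 mM | 0.250 mM | 0.750 mM | 0.250 mM | 0.250 mM |
| target |  |  |  |  | 25.0 mM |
| time |  |  |  |  | 7.0 min |

| run | time / min | [target] / mM |
|---|---|---|
| summer run | 1.0 | 6.6 |
| summer run | 2.0 | 11.3 |
| summer run | 3.0 | 13.9 |
| summer run | 4.0 | 15.7 |
| summer run | 5.0 | 15.8 |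
| summer run | 6.0 | 16.2 |
| summer run | 7.0 | 16.7 |
| midnight run | 1.0 | 4.2 |
| midnight run | 2.0 | 7.0 |
| midnight run | 3.0 | 8.1 |
| midnight run | 4.0 | 10.1 |
| midnight run | 5.0 | 10.4 |
| midnight run | 6.0 | 11.2 |
| midnight run | 7.0 | 11.4 |
| noon run | 1.0 | 17.0 |
| noon run | 2.0 | 24.2 |
| noon run | 3.0 | 26.9 |
| noon run | 4.0 | 28.5 |
| noon run | 5.0 | 28.5 |
| noon run | 6.0 | 29.7 |
| noon run | 7.0 | 29.1 |
| autumn run | 1.0 | 13.4 |
| autumn run | 2.0 | 21.0 |
| autumn run | 3.0 | 25.6 |
| autumn run | 4.0 | 26.8 |
| autumn run | 5.0 | 28.1 |
| autumn run | 6.0 | 28.9 |
| autumn run | 7.0 | 28.8 |

(each reading ± 0.3 mM)

- Overall: starting material -> target, with free catalyst as catalyst.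
- Constant volume, constant temperature.
- An order is taken over about fifteen percent of the charge, up and down.
- A share of target counts the target that was charged too.

1. order of the initial rate in [free catalyst], near the charge of the summer run, the rate being that where two percent of its starting material are target
2. order of the initial rate in [starting material], near the charge of the summer run, the rate being that where two percent of its starting material are target (one fixed amount of target, the same in the runs compared)
3. target in the dusk run at 7.0 min, as a share of the starting material charged

- The crude bounds came first: the dusk flask starts at 50.0% target, and adding the summer run's last reading to its charge gives 83.4%.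
- From its first minute to the minute ending at 3.0 min, the noon run's gain fell at 0.920 /min, and this fade, the fractional fall of the rate per minute, is higher than the 0.466 /min of the summer run.
- The autumn run, whose target had reached about the dusk charge, read 0.632 /min from the minute ending at 3.0 min to that ending at 5.0 min.
- Carrying the summer fade back half a minute gave a start rate of 8.33 mM/min, which I assumed for the dusk flask, whose starting material and free catalyst match the summer charge.
- Taking the autumn fade as floor and the noon fade as ceiling, I committed to a dusk share between 68.1% and 76.4%.
- First-minute gains of the autumn and summer runs gave an order of 1.02 in starting material, and the noon and summer start rates gave 1.07 in free catalyst, so I expected about one for each.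
- The forecast gave 0.97 in free catalyst, 0.95 in starting material and 67% for dusk, saying “this isn't equilibrium: the catalyst is dying”; its dusk share lies just below my bracket.
- The flask gave 1.0 in free catalyst, 1.0 in starting material and 69.8% for dusk, inside my bracket, with the forecast within its margins.

    free catalyst + starting material → target + free catalyst (660.0 /M/min)
    free catalyst + target → spent catalyst + target (18.30 /M/min)
    starting material → decomposed substrate (0.1800 /min)

- The dusk gain of 9.91 mM by 7.0 min implies from my start rate a fade of 0.840 /min, below the noon ceiling of 0.920 /min. The same division on the noon run, 24 mM/min over 0.920 /min, gives 26.1 mM against a last reading of 29.1 mM. The reaction of free catalyst with target to spent catalyst leaves the order in starting material at 1.0 when removed, but the dusk share at 7.0 min is lower because of it: the simulated run without it reaches 93.6% instead of 69.8%.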